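**Retrosynthetic overview**
1. Last bond formed: the C14–O ester bond, by carboxylate opening of a ring A spiro-epoxide with the unprotected ring B dihydroxy acid (alkyl C–O, not acyl C–O), then removal of one tert-butyl ester.
2. Ring B acid: from a ring-A-type exo-methylene β,γ-unsaturated acid of the mirror-image series by decarboxylative epoxide fragmentation (C2' leaves as CO2; the C1'=C10' alkene and C14' OH appear).
3. Both series: exo-methylene from a C10 ketone; seven-membered lactone by ring-closing metathesis, which fixes the E-acrylate of both halves; vinyl group from a lactol Wittig reaction.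
4. Carbocycle: endo Diels–Alder reaction of one silyloxydiene with (5S)-d- or (5R)-l-menthyloxyfuranone sets C1, C6 and C7 of each half.
5. Ring order: cyclohexane (Diels–Alder), then oxepinone (metathesis), then oxirane; the cyclohexene of ring B is unveiled from the same cyclohexane by loss of CO2.

Assumption: the SMILES is taken literally, so C6' and C7' of ring B are the mirror image of C6 and C7 of ring A and the halves need antipodal series; both 5-(menthyloxy)furanone antipodes and both 2-(bromomethyl)acrylates are purchased.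

Locants in names: ring carbons C1 (carries carboxyl C2), C6 (carries C5), C7 (carries isopropyl), C10 (carries C14); acrylate unit C5=C4(C3)–C15; primes for ring B; β = face of the isopropyl group, α = the opposite face.

**Route**

Step 1
Reactants: 1 3-methylbutanal; 2 (triphenylphosphoranylidene)acetaldehyde
Product: 3 (E)-5-methylhex-2-enal
Conditions: toluene, 80 °C
Reagents that add atoms: none
Why: Wittig olefination with the stabilised formylmethylene ylide is E-selective and stops at the enal when the aldehyde is in excess.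

Step 2
Reactants: 3 (E)-5-methylhex-2-enal
Product: 4 tert-butyl(dimethyl){[(1E,3E)-5-methylhexa-1,3-dien-1-yl]oxy}silane
Conditions: TBSOTf, Et3N, Et2O, 0 °C → rt
Reagents that add atoms: tert-butyldimethylsilyl trifluoromethanesulfonate, CC(C)(C)[Si](C)(C)OS(=O)(=O)C(F)(F)F
Why: γ-enolisation with O-silylation (silyl dienol ether formation) gives mainly the (1E,3E)-diene, the only isomer that can reach the s-cis conformation needed next.

Step 3
Reactants: 4 silyloxydiene; 5 (5S)-5-(d-menthyloxy)furan-2(5H)-one
Product: 6 cis-fused 7-(TBS-oxy)-3-(d-menthyloxy)-4-isopropyl-3a,4,7,7a-tetrahydro-2-benzofuran-1(3H)-one (H-3a, H-4, H-7, H-7a all cis; menthyloxy trans to the carbocycle)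
Conditions: toluene, BHT (cat.), 115 °C, sealed tube
Reagents that add atoms: none
Why: thermal Diels–Alder reaction in which the diene adds anti to the menthyloxy group (absolute control), endo (isopropyl and silyloxy cis to the lactone) and with the oxygenated terminus bonding to the lactone α-carbon, so C1, C6 and C7 of ring A are set in one step.

Step 4
Reactants: 6 Diels–Alder adduct
Product: 7 the ring-saturated (hexahydro) analogue of 6
Conditions: H2 (1 atm), PtO2, EtOAc, rt
Reagents that add atoms: none
Why: heterogeneous hydrogenation removes the only C=C and touches no stereocentre.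

Step 5
Reactants: 7 saturated adduct
Product: 8 cis-fused 3,7-dihydroxy-4-isopropylhexahydro-2-benzofuran-1(3H)-one (lactol, both C3 epimers; 10β-OH)
Conditions: 2 M aq. HCl/THF, 50 °C
Reagents that add atoms: water, O
Why: acid hydrolysis of the pseudo-ester acetal and the silyl ether releases the auxiliary while the aldehyde stays locked as the cis-fused lactol, so C6 cannot epimerise, and no acid-labile alkene is present yet.

Step 6
Reactants: 8 lactol
Product: 9 all-cis 2-ethenyl-6-hydroxy-3-isopropylcyclohexane-1-carboxylic acid (carboxyl, vinyl, isopropyl and hydroxyl all β)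
Conditions: Ph3PCH3Br, KOtBu, THF, −78 → 0 °C; aq. citric acid work-up
Reagents that add atoms: methyltriphenylphosphonium bromide, C[P+](c1ccccc1)(c1ccccc1)c1ccccc1.[Br-]
Why: Wittig methylenation of the lactol through its open aldehyde–carboxylate form, where fast addition of the unstabilised ylide at low temperature outruns enolisation and keeps the cis C1/C6/C7 arrangement.

Step 7
Reactants: 9 vinyl hydroxy acid; 10 tert-butyl 2-(bromomethyl)acrylate
Product: 11 2-(tert-butoxycarbonyl)prop-2-en-1-yl ester of 9
Conditions: KHCO3, DMF, rt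
Reagents that add atoms: none
Why: carboxylate O-alkylation by the allylic bromide (SN2 and SN2′ give the same ester), with bicarbonate too weak to deprotonate the secondary alcohol.

Step 8
Reactants: 11 diene ester
Product: 12 tert-butyl cis-fused 9-hydroxy-6-isopropyl-1-oxo-1,3,5a,6,7,8,9,9a-octahydro-2-benzoxepine-4-carboxylate (H-5a, H-6, H-9, H-9a all cis)
Conditions: RuCl2(H2IMes)(=CH-C6H4-2-OiPr) (second-generation Hoveyda–Grubbs catalyst, 10 mol %), toluene (0.002 M), 80 °C
Reagents that add atoms: none
Why: ring-closing metathesis between the vinyl group and the 1,1-disubstituted acrylate; the seven-membered ring can only hold C15 cis to C6, which is the required alkene geometry (ester trans to the ring).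

Step 9
Reactants: 12 hydroxy lactone
Product: 13 tert-butyl cis-fused 6-isopropyl-1,9-dioxo-1,3,5a,6,7,8,9,9a-octahydro-2-benzoxepine-4-carboxylate
Conditions: Dess–Martin periodinane, CH2Cl2, rt
Reagents that add atoms: none
Why: Dess–Martin oxidation of the secondary alcohol under non-basic conditions gives the β-keto lactone, with C1 held cis by the ring fusion.

Step 10
Reactants: 13 β-keto lactone
Product: 14 tert-butyl cis-fused 6-isopropyl-9-methylidene-1-oxo-1,3,5a,6,7,8,9,9a-octahydro-2-benzoxepine-4-carboxylate
Conditions: Zn, CH2Br2, TiCl4 (Lombardo reagent), THF/CH2Cl2, 0 °C → rt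
Reagents that add atoms: dibromomethane, BrCBr
Why: Takai–Lombardo methylenation, whose non-basic gem-dimetallic reagent adds to the ketone without enolising the β-keto lactone and leaves lactone and ester carbonyls alone.

Step 11
Reactants: 14 exo-methylene lactone
Product: 15 ring A spiro-epoxide, tert-butyl 6-isopropyl-1-oxo-hexahydro-spiro[2-benzoxepine-9,2'-oxirane]-4-carboxylate (epoxide O α, CH2 β)
Conditions: mCPBA, CH2Cl2, 0 °C
Reagents that add atoms: 3-chloroperbenzoic acid, OOC(=O)c1cccc(Cl)c1
Why: Prilezhaev epoxidation of the only electron-rich alkene from the α face (the β face is shielded by the syn-axial C5 and the lactone), which sets C10 with oxygen α and CH2 β.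

Step 12
Reactants: 4 silyloxydiene; 16 (5R)-5-(l-menthyloxy)furan-2(5H)-one
Product: 17 the enantiomer of 6 (built on l-menthol)
Conditions: toluene, BHT (cat.), 115 °C, sealed tube
Reagents that add atoms: none
Why: the same anti, endo, ortho-selective Diels–Alder reaction as in step 3 with the antipodal auxiliary, which sets C6' and C7' in the mirror-image sense that ring B requires.

Step 13
Reactants: 17 antipodal adduct
Product: 18 the enantiomer of 7
Conditions: H2 (1 atm), PtO2, EtOAc, rt
Reagents that add atoms: none
Why: heterogeneous hydrogenation of the only C=C, with no stereocentre touched.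

Step 14
Reactants: 18 saturated antipodal adduct
Product: 19 the enantiomer of lactol 8
Conditions: 2 M aq. HCl/THF, 50 °C
Reagents that add atoms: water, O
Why: acid hydrolysis of the acetal and silyl ether as in step 5, with the aldehyde held as the cis-fused lactol so that C6' keeps its configuration.

Step 15
Reactants: 19 antipodal lactol
Product: 20 the enantiomer of 9
Conditions: Ph3PCH3Br, KOtBu, THF, −78 → 0 °C; aq. citric acid work-up
Reagents that add atoms: methyltriphenylphosphonium bromide, C[P+](c1ccccc1)(c1ccccc1)c1ccccc1.[Br-]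
Why: Wittig methylenation of the lactol as in step 6, fast enough at low temperature to avoid epimerisation at C6'.

Step 16
Reactants: 20 antipodal vinyl hydroxy acid; 21 methyl 2-(bromomethyl)acrylate
Product: 22 2-(methoxycarbonyl)prop-2-en-1-yl ester of 20
Conditions: KHCO3, DMF, rt
Reagents that add atoms: none
Why: carboxylate O-alkylation as in step 7; a methyl ester is chosen because this series is fully saponified later.

Step 17
Reactants: 22 antipodal diene ester
Product: 23 methyl ester analogue of 12 with the enantiomeric ring system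
Conditions: RuCl2(H2IMes)(=CH-C6H4-2-OiPr) (second-generation Hoveyda–Grubbs catalyst, 10 mol %), toluene (0.002 M), 80 °C
Reagents that add atoms: none
Why: ring-closing metathesis as in step 8; the ring locks C15' cis to C6', which becomes the E-acrylate of ring B after ring opening.

Step 18
Reactants: 23 antipodal hydroxy lactone
Product: 24 methyl ester analogue of 13 with the enantiomeric ring system
Conditions: Dess–Martin periodinane, CH2Cl2, rt
Reagents that add atoms: none
Why: Dess–Martin oxidation of the secondary alcohol to the β-keto lactone.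

Step 19
Reactants: 24 antipodal β-keto lactone
Product: 25 methyl ester analogue of 14 with the enantiomeric ring system
Conditions: Zn, CH2Br2, TiCl4 (Lombardo reagent), THF/CH2Cl2, 0 °C → rt
Reagents that add atoms: dibromomethane, BrCBr
Why: non-basic Takai–Lombardo methylenation of the ketone as in step 10.

Step 20
Reactants: 25 antipodal exo-methylene lactone
Product: 26 all-cis 2-[(1E)-2-carboxy-3-hydroxyprop-1-en-1-yl]-3-isopropyl-6-methylidenecyclohexane-1-carboxylic acid (antipodal series)
Conditions: LiOH, THF/MeOH/H2O, 40 °C; then 1 M HCl to pH 3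
Reagents that add atoms: lithium hydroxide, [Li+].[OH-]
Why: saponification (acyl substitution) of the lactone and the methyl ester frees both carboxyls and the C15' alcohol without changing the alkene geometry or C6'/C7'.

Step 21
Reactants: 26 hydroxy diacid
Product: 28 (2E)-2-(hydroxymethyl)-3-[(1R,6S)-3-(hydroxymethyl)-6-isopropylcyclohex-2-en-1-yl]prop-2-enoic acid, via spiro-epoxy diacid 27 (not isolated)
Conditions: dimethyldioxirane (1.0 equiv), acetone, −20 °C; then PPTS (10 mol %), 40 °C
Reagents that add atoms: dimethyldioxirane, CC1(C)OO1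
Why: Proposed new method: the dioxirane epoxidises only the electron-rich 1,1-disubstituted alkene, and on mild acid activation the tertiary C10'–O bond of the β,γ-epoxy acid ionises while the neighbouring C2' carboxyl is lost as CO2 (Grob-type decarboxylative ring opening), giving the C1'=C10' alkene and the C14' alcohol regiospecifically with C6'/C7' untouched; the closest known chemistry is decarboxylative elimination of carboxylic acids bearing a β leaving group (β-halo acids, β-lactone thermolysis, amide-acetal dehydration of β-hydroxy acids) and peracid oxidative decarboxylation of β,γ-unsaturated acids.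

Step 22
Reactants: 15 ring A spiro-epoxide; 28 ring B dihydroxy acid
Product: 29 tert-butyl ester of the target
Conditions: Cs2CO3 (0.2 equiv), DMF, 60 °C
Reagents that add atoms: none
Why: SN2 ring opening of the 2,2-disubstituted epoxide by the carboxylate at the unsubstituted carbon C14 (known carboxylate–epoxide addition); C10 is not touched, so the tertiary α-hydroxyl appears with retention, and the neutral primary alcohols of 28 do not compete.

Step 23
Reactants: 29 tert-butyl ester of the target
Product: 30 CNP0361406.12 (target)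
Conditions: CF3CO2H/CH2Cl2 (1:4), 0 °C
Reagents that add atoms: none
Why: acidolysis of the tert-butyl ester (E1 loss of isobutene) frees the ring A carboxylic acid while the other esters and the alcohols survive brief cold acid.

**Compound list**

1 | 3-methylbutanal | CC(C)CC=O | starting material
2 | (triphenylphosphoranylidene)acetaldehyde | O=CC=P(c1ccccc1)(c1ccccc1)c1ccccc1 | starting material
3 | (E)-5-methylhex-2-enal | CC(C)C/C=C/C=O | intermediate
4 | tert-butyl(dimethyl){[(1E,3E)-5-methylhexa-1,3-dien-1-yl]oxy}silane | CC(C)/C=C/C=C/O[Si](C)(C)C(C)(C)C | intermediate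
5 | (5S)-5-{[(1S,2R,5S)-2-isopropyl-5-methylcyclohexyl]oxy}furan-2(5H)-one | O=C1C=C[C@@H](O[C@H]2C[C@@H](C)CC[C@@H]2C(C)C)O1 | starting material
6 | Diels–Alder adduct, all-cis, d-menthyl acetal | CC(C)[C@H]1C=C[C@@H](O[Si](C)(C)C(C)(C)C)[C@H]2C(=O)O[C@H](O[C@H]3C[C@@H](C)CC[C@@H]3C(C)C)[C@@H]12 | intermediate
7 | ring-saturated adduct | CC(C)[C@H]1CC[C@@H](O[Si](C)(C)C(C)(C)C)[C@H]2C(=O)O[C@H](O[C@H]3C[C@@H](C)CC[C@@H]3C(C)C)[C@@H]12 | intermediate
8 | cis-fused hydroxy lactol (C3 epimers) | CC(C)[C@H]1CC[C@@H](O)[C@H]2C(=O)OC(O)[C@@H]12 | intermediate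
9 | all-cis 2-ethenyl-6-hydroxy-3-isopropylcyclohexane-1-carboxylic acid | CC(C)[C@H]1CC[C@@H](O)[C@@H](C(=O)O)[C@H]1C=C | intermediate
10 | tert-butyl 2-(bromomethyl)acrylate | C=C(CBr)C(=O)OC(C)(C)C | starting material
11 | 2-(tert-butoxycarbonyl)allyl ester of 9 | CC(C)[C@H]1CC[C@@H](O)[C@@H](C(=O)OCC(=C)C(=O)OC(C)(C)C)[C@H]1C=C | intermediate
12 | seven-membered lactone, 10β-hydroxy, tert-butyl ester | CC(C)[C@H]1CC[C@@H](O)[C@H]2C(=O)OCC(C(=O)OC(C)(C)C)=C[C@@H]12 | intermediate
13 | β-keto lactone, tert-butyl ester | CC(C)[C@H]1CCC(=O)[C@H]2C(=O)OCC(C(=O)OC(C)(C)C)=C[C@@H]12 | intermediate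
14 | exo-methylene lactone, tert-butyl ester | CC(C)[C@H]1CCC(=C)[C@H]2C(=O)OCC(C(=O)OC(C)(C)C)=C[C@@H]12 | intermediate
15 | ring A spiro-epoxide (O α, CH2 β) | CC(C)[C@H]1CC[C@@]3(CO3)[C@H]2C(=O)OCC(C(=O)OC(C)(C)C)=C[C@@H]12 | intermediate
16 | (5R)-5-{[(1R,2S,5R)-2-isopropyl-5-methylcyclohexyl]oxy}furan-2(5H)-one | O=C1C=C[C@H](O[C@@H]2C[C@H](C)CC[C@H]2C(C)C)O1 | starting material
17 | enantiomer of 6 | CC(C)[C@@H]1C=C[C@H](O[Si](C)(C)C(C)(C)C)[C@@H]2C(=O)O[C@@H](O[C@@H]3C[C@H](C)CC[C@H]3C(C)C)[C@H]12 | intermediate
18 | enantiomer of 7 | CC(C)[C@@H]1CC[C@H](O[Si](C)(C)C(C)(C)C)[C@@H]2C(=O)O[C@@H](O[C@@H]3C[C@H](C)CC[C@H]3C(C)C)[C@H]12 | intermediate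
19 | enantiomer of 8 (C3 epimers) | CC(C)[C@@H]1CC[C@H](O)[C@@H]2C(=O)OC(O)[C@H]12 | intermediate
20 | enantiomer of 9 | CC(C)[C@@H]1CC[C@H](O)[C@H](C(=O)O)[C@@H]1C=C | intermediate
21 | methyl 2-(bromomethyl)acrylate | C=C(CBr)C(=O)OC | starting material
22 | 2-(methoxycarbonyl)allyl ester of 20 | CC(C)[C@@H]1CC[C@H](O)[C@H](C(=O)OCC(=C)C(=O)OC)[C@@H]1C=C | intermediate
23 | antipodal seven-membered lactone, hydroxy, methyl ester | CC(C)[C@@H]1CC[C@H](O)[C@@H]2C(=O)OCC(C(=O)OC)=C[C@H]12 | intermediate
24 | antipodal β-keto lactone, methyl ester | CC(C)[C@@H]1CCC(=O)[C@@H]2C(=O)OCC(C(=O)OC)=C[C@H]12 | intermediate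
25 | antipodal exo-methylene lactone, methyl ester | CC(C)[C@@H]1CCC(=C)[C@@H]2C(=O)OCC(C(=O)OC)=C[C@H]12 | intermediate
26 | antipodal-series hydroxy diacid with exo-methylene | CC(C)[C@@H]1CCC(=C)[C@H](C(=O)O)[C@@H]1/C=C(\CO)C(=O)O | intermediate
27 | spiro-epoxy diacid (epoxide O trans to the ring carboxyl; this centre is lost in the next event) | CC(C)[C@@H]1CC[C@]2(CO2)[C@H](C(=O)O)[C@@H]1/C=C(\CO)C(=O)O | intermediate
28 | (2E)-2-(hydroxymethyl)-3-[(1R,6S)-3-(hydroxymethyl)-6-isopropylcyclohex-2-en-1-yl]prop-2-enoic acid | OC(=O)/C(=C/[C@H]1C=C(CO)CC[C@H]1C(C)C)CO | intermediate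
29 | tert-butyl ester of the target | CC(C)[C@H]1CC[C@@](O)(COC(=O)/C(=C/[C@H]2C=C(CO)CC[C@H]2C(C)C)CO)[C@H]2C(=O)OCC(C(=O)OC(C)(C)C)=C[C@@H]12 | intermediate
30 | CNP0361406.12 | CC(C)[C@H]1CC[C@@](O)(COC(=O)/C(=C/[C@H]2C=C(CO)CC[C@H]2C(C)C)CO)[C@H]2C(=O)OCC(C(=O)O)=C[C@@H]12 | target

**Totals and risks**

Total step count: 23. Longest linear sequence: 14 (steps 1, 2, 12–21, 22, 23).

Most likely to fail, step 21 (decarboxylative epoxide fragmentation): the epoxy acid may lactonise at C14' or rearrange instead of losing CO2. Fallback: set out from 26 and use kinetic iodolactonisation (iodine, NaHCO3, H2O/CH2Cl2, 0 °C), in which the C2' carboxylate closes on the tertiary carbon to give the iodomethyl β-lactone F1. Heating in toluene at 90 °C extrudes CO2 by cycloreversion and gives the allylic iodide F2 with the same regiodefined ring alkene. Hydrolysis (NaHCO3, aqueous acetone, 40 °C) comes back to the route at 28.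

Step 22 (epoxide opening by the carboxylate): the CH2 of the epoxide is axial and neopentyl-like, so substitution may be slow or the allylic lactone may be attacked. Fallback: switch from alkyl C–O to acyl C–O bond formation. Set out from 14 and dihydroxylate (OsO4 cat., N-methylmorpholine N-oxide, acetone/H2O, α face) to the C10,C14-diol F3. In parallel, set out from 28 and persilylate (TBSCl, imidazole, DMF) to the tris-silyl compound F4, then cleave its silyl ester (K2CO3, MeOH/H2O) to the bis-silyl ether acid F5. Yamaguchi esterification (2,4,6-trichlorobenzoyl chloride, Et3N, then DMAP) of F5 with the primary hydroxyl of F3 gives the protected ester F6, and HF·pyridine removes both silyl ethers and comes back to the route at 29.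

Step 8 (ring-closing metathesis to a seven-membered lactone with a trisubstituted enoate; the same holds for step 17): the s-trans ester preference and the hindered acrylate may stop ring closure. Fallback: make the alkene first and close the ring through oxygen. Set out from 8 and run a Horner–Wadsworth–Emmons reaction on the lactol with tert-butyl 2-(diethoxyphosphoryl)-3-[(tert-butyldimethylsilyl)oxy]propanoate (NaH, THF, 0 °C, E-selective) to the seco acid F7. HF·pyridine gives the allylic alcohol F8. Mitsunobu lactonisation (PPh3, DIAD, toluene, high dilution; the primary allylic alcohol is activated in preference to the secondary one) closes the ring and comes back to the route at 12.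

**Further compounds**

F1 | step 21 | iodomethyl cis-fused β-lactone of 26 | CC(C)[C@@H]1CC[C@]2(CI)OC(=O)[C@@H]2[C@@H]1/C=C(\CO)C(=O)O
F2 | step 21 | allylic iodide, 14'-iodo analogue of 28 | CC(C)[C@@H]1CCC(CI)=C[C@@H]1/C=C(\CO)C(=O)O
F3 | step 22 | C10,C14-diol of the ring A lactone (10α-OH), tert-butyl ester | CC(C)[C@H]1CC[C@@](O)(CO)[C@H]2C(=O)OCC(C(=O)OC(C)(C)C)=C[C@@H]12
F4 | step 22 | tris-TBS derivative of 28 (two silyl ethers, one silyl ester) | CC(C)(C)[Si](C)(C)OC(=O)/C(=C/[C@H]1C=C(CO[Si](C)(C)C(C)(C)C)CC[C@H]1C(C)C)CO[Si](C)(C)C(C)(C)C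
F5 | step 22 | bis-TBS ether of acid 28 | OC(=O)/C(=C/[C@H]1C=C(CO[Si](C)(C)C(C)(C)C)CC[C@H]1C(C)C)CO[Si](C)(C)C(C)(C)C
F6 | step 22 | bis-TBS ether of 29 | CC(C)[C@H]1CC[C@@](O)(COC(=O)/C(=C/[C@H]2C=C(CO[Si](C)(C)C(C)(C)C)CC[C@H]2C(C)C)CO[Si](C)(C)C(C)(C)C)[C@H]2C(=O)OCC(C(=O)OC(C)(C)C)=C[C@@H]12
F7 | step 8 | seco acid with E-acrylate tert-butyl ester and TBS ether at C15 | CC(C)[C@H]1CC[C@@H](O)[C@@H](C(=O)O)[C@H]1/C=C(\CO[Si](C)(C)C(C)(C)C)C(=O)OC(C)(C)C
F8 | step 8 | seco acid with free C15 alcohol | CC(C)[C@H]1CC[C@@H](O)[C@@H](C(=O)O)[C@H]1/C=C(\CO)C(=O)OC(C)(C)C
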